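**Strategy.** The six-membered ring is traced back to a cyclopentanol. Its contiguous triad C(=CH2)–CH(CH2R)–C(CH3)2 arises when the CMe2 ring carbon of (1R)-2,2-dimethyl-1-[(2S)-oxiran-2-yl]cyclopentan-1-ol shifts from the carbinol carbon to the oxirane CH. This Lewis-acid semipinacol rearrangement expands the ring by one carbon, sets the only stereocentre by inversion of an epoxide centre (installed by Sharpless epoxidation and Payne inversion), places the ketone (later =CH2) and frees a CH2OH handle in one operation. The handle becomes a Grignard reagent that is joined to an 8-bromogeranyl unit; the malonate half ester is added last.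

Key step: step 6

Remark: compounds 1, 2, 12 and 18 are taken as commercial; the enantiomeric purity rests on step 3 and is carried on by stereospecific steps.

**Step 1**
Reactants: 1 2,2-dimethylcyclopentan-1-one; 2 triethyl phosphonoacetate
Product: 3 ethyl (2E)-(2,2-dimethylcyclopentylidene)acetate
Conditions: NaH, THF, 0 °C → reflux
Reagents that add atoms: none
Why: Horner–Wadsworth–Emmons olefination of the hindered but reactive cyclopentanone, in which the ester is expected to end up trans to the CMe2 carbon (E) for steric reasons.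

**Step 2**
Reactants: 3 ethyl (2E)-(2,2-dimethylcyclopentylidene)acetate
Product: 4 (2E)-2-(2,2-dimethylcyclopentylidene)ethan-1-ol
Conditions: i-Bu2AlH (DIBAL-H), CH2Cl2, −78 → 0 °C
Reagents that add atoms: none
Why: 1,2-reduction of the enoate with DIBAL-H should give the allylic alcohol without change of alkene geometry.

**Step 3**
Reactants: 4 (2E)-2-(2,2-dimethylcyclopentylidene)ethan-1-ol
Product: 5 [(2R,3R)-4,4-dimethyl-1-oxaspiro[2.4]heptan-2-yl]methanol
Conditions: Ti(OiPr)4 (cat.), D-(−)-diethyl tartrate (cat.), t-BuOOH, 4 Å molecular sieves, CH2Cl2, −20 °C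
Reagents that add atoms: tert-butyl hydroperoxide, CC(C)(C)OO
Why: Sharpless asymmetric epoxidation of a 3,3-disubstituted E-allylic alcohol, a substrate class that reacts with high enantioselectivity; the D-(−)-tartrate should give the (2R,3R)-epoxide (the mirror image of the (2S,3S) sense of the L-(+)-ester), so both oxirane centres are set by the catalyst.

**Step 4**
Reactants: 5 [(2R,3R)-4,4-dimethyl-1-oxaspiro[2.4]heptan-2-yl]methanol
Product: 6 (1S)-1-[(1R)-1-hydroxy-2,2-dimethylcyclopentyl]ethane-1,2-diol
Conditions: 0.5 M NaOH, t-BuOH/H2O, 70 °C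
Reagents that add atoms: water, O
Why: Payne rearrangement–opening, in which the primary alkoxide displaces the oxirane oxygen at C2 with inversion and hydroxide opens the transient terminal epoxide at its CH2 (direct hydroxide attack at C2 would give the same triol), so the secondary carbinol becomes (S) while the tertiary centre is untouched, which gives the relative configuration that step 6 needs.

**Step 5**
Reactants: 6 (1S)-1-[(1R)-1-hydroxy-2,2-dimethylcyclopentyl]ethane-1,2-diol
Product: 8 (1R)-2,2-dimethyl-1-[(2S)-oxiran-2-yl]cyclopentan-1-ol, via primary tosylate 7 (not isolated)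
Conditions: TsCl, Et3N, Bu2SnO (cat.), CH2Cl2, 0 °C → rt; then DBU, rt
Reagents that add atoms: p-toluenesulfonyl chloride, Cc1ccc(cc1)S(Cl)(=O)=O (its atoms stay only in intermediate 7)
Why: tin-catalysed selective sulfonylation of the primary hydroxyl and 3-exo-tet closure from the secondary oxygen should give the terminal epoxide with retention at the stereocentre (its C–O bond is not broken), and the amine base avoids the tertiary alkoxide that could rearrange 8 back to 5.

**Step 6**
Reactants: 8 (1R)-2,2-dimethyl-1-[(2S)-oxiran-2-yl]cyclopentan-1-ol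
Product: 9 (2R)-2-(hydroxymethyl)-3,3-dimethylcyclohexan-1-one
Conditions: BF3·OEt2, CH2Cl2, −78 → −40 °C
Reagents that add atoms: none
Why: BF3 binds the oxirane oxygen and, as the C–O bond at the oxirane CH stretches, the antiperiplanar ring bond from the carbinol carbon to the CMe2 carbon shifts onto that CH while the carbinol oxygen becomes the carbonyl, so the cyclopentanol becomes a cyclohexanone by a one-carbon ring expansion and the oxirane is left as CH2OH. The closest known reaction type is the semipinacol rearrangement of 2,3-epoxy alcohols (α-hydroxy epoxides), which is established for ring expansion of cycloalkanols. The six-membered ring is not closed by a cyclisation but arises by this suprafacial 1,2-shift of a ring C–C bond (formally a 3-exo-tet attack of the σ bond on the oxirane carbon). The new ring stereocentre forms with inversion at the oxirane CH, so it is controlled by the (2S) epoxide centre of 8, while the carbinol centre is destroyed. The step needs migration of the CMe2 carbon and not of the ring CH2: the tertiary alkyl carbon has the higher migratory aptitude, and the (1R,2S) relative configuration secured by the inversion in step 4 lets the oxirane CH2 sit beside the chelated hydroxyl in the transition state for CMe2 migration, whereas CH2 migration would press it against the gem-dimethyl carbon. Low temperature and a Lewis acid without a nucleophilic counter-ion should hold back hydride shift and external opening at the terminal carbon.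

**Step 7**
Reactants: 9 (2R)-2-(hydroxymethyl)-3,3-dimethylcyclohexan-1-one
Product: 10 [(1S)-2,2-dimethyl-6-methylidenecyclohexyl]methanol
Conditions: Zn, CH2Br2, TiCl4 (excess reagent), THF/CH2Cl2, 0 °C → rt
Reagents that add atoms: dibromomethane, BrCBr
Why: Lombardo–Takai methylenation, a non-basic reagent that should convert the hindered, enolisable ketone without epimerising the α-stereocentre and that tolerates the free hydroxyl when used in excess.

**Step 8**
Reactants: 10 [(1S)-2,2-dimethyl-6-methylidenecyclohexyl]methanol
Product: 11 (2S)-2-(iodomethyl)-1,1-dimethyl-3-methylidenecyclohexane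
Conditions: I2, PPh3, imidazole, toluene, rt → 60 °C
Reagents that add atoms: iodine, II
Why: Appel-type iodination (Garegg conditions), an SN2 displacement of the alkoxyphosphonium group at the primary carbon that leaves the adjacent stereocentre and the exocyclic alkene untouched.

**Step 9**
Reactants: 12 geranyl acetate
Product: 13 (2E,6E)-8-hydroxy-3,7-dimethylocta-2,6-dien-1-yl acetate
Conditions: SeO2 (cat.), t-BuOOH, salicylic acid (cat.), CH2Cl2, rt
Reagents that add atoms: tert-butyl hydroperoxide, CC(C)(C)OO
Why: Riley allylic oxidation (ene reaction, then [2,3]-sigmatropic shift), which is selective for the E-methyl group of the terminal trisubstituted alkene.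

**Step 10**
Reactants: 13 (2E,6E)-8-hydroxy-3,7-dimethylocta-2,6-dien-1-yl acetate
Product: 14 (2E,6E)-8-bromo-3,7-dimethylocta-2,6-dien-1-yl acetate
Conditions: CBr4, PPh3, CH2Cl2, 0 °C
Reagents that add atoms: carbon tetrabromide, BrC(Br)(Br)Br
Why: Appel bromination of the primary allylic alcohol, which at low temperature should proceed by SN2 without allylic transposition or loss of E geometry.

**Step 11**
Reactants: 11 (2S)-2-(iodomethyl)-1,1-dimethyl-3-methylidenecyclohexane; 14 (2E,6E)-8-bromo-3,7-dimethylocta-2,6-dien-1-yl acetate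
Product: 16 (2E,6E)-9-[(1S)-2,2-dimethyl-6-methylidenecyclohexyl]-3,7-dimethylnona-2,6-dien-1-yl acetate, via Grignard reagent 15 (not isolated)
Conditions: Mg, THF, rt → 40 °C; then 14, Li2CuCl4 (cat.), THF, −78 → 0 °C
Reagents that add atoms: magnesium, [Mg] (held only in intermediate 15)
Why: copper-catalysed Grignard cross-coupling of Kochi type, in which the primary alkylmagnesium reagent should substitute the allylic bromide at its CH2 terminus with retention of the E alkene, the acetate surviving at low temperature and the ring stereocentre not being involved.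

**Step 12**
Reactants: 16 (2E,6E)-9-[(1S)-2,2-dimethyl-6-methylidenecyclohexyl]-3,7-dimethylnona-2,6-dien-1-yl acetate
Product: 17 (2E,6E)-9-[(1S)-2,2-dimethyl-6-methylidenecyclohexyl]-3,7-dimethylnona-2,6-dien-1-ol
Conditions: K2CO3, MeOH, rt
Reagents that add atoms: none
Why: base-catalysed methanolysis of the acetate, which should not affect the three alkenes.

**Step 13**
Reactants: 17 (2E,6E)-9-[(1S)-2,2-dimethyl-6-methylidenecyclohexyl]-3,7-dimethylnona-2,6-dien-1-ol; 18 Meldrum's acid (2,2-dimethyl-1,3-dioxane-4,6-dione)
Product: 19 3-{[(2E,6E)-9-[(1S)-2,2-dimethyl-6-methylidenecyclohexyl]-3,7-dimethylnona-2,6-dien-1-yl]oxy}-3-oxopropanoic acid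
Conditions: toluene, 90 °C
Reagents that add atoms: none
Why: ring-opening acylation of the alcohol by Meldrum's acid with loss of acetone should give the malonic acid half ester directly, at a temperature too low for decarboxylation.

**Compound list**

1 | 2,2-dimethylcyclopentan-1-one | CC1(C)CCCC1=O | starting material
2 | triethyl phosphonoacetate | CCOC(=O)CP(=O)(OCC)OCC | starting material
3 | ethyl (2E)-(2,2-dimethylcyclopentylidene)acetate | CCOC(=O)/C=C1\CCCC1(C)C | intermediate
4 | (2E)-2-(2,2-dimethylcyclopentylidene)ethan-1-ol | OC/C=C1\CCCC1(C)C | intermediate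
5 | [(2R,3R)-4,4-dimethyl-1-oxaspiro[2.4]heptan-2-yl]methanol | OC[C@H]1O[C@@]12CCCC2(C)C | intermediate
6 | (1S)-1-[(1R)-1-hydroxy-2,2-dimethylcyclopentyl]ethane-1,2-diol | OC[C@H](O)[C@@]1(O)CCCC1(C)C | intermediate
7 | (2S)-2-hydroxy-2-[(1R)-1-hydroxy-2,2-dimethylcyclopentyl]ethyl 4-methylbenzenesulfonate | Cc1ccc(cc1)S(=O)(=O)OC[C@H](O)[C@@]1(O)CCCC1(C)C | intermediate
8 | (1R)-2,2-dimethyl-1-[(2S)-oxiran-2-yl]cyclopentan-1-ol | O[C@]1([C@@H]2CO2)CCCC1(C)C | intermediate
9 | (2R)-2-(hydroxymethyl)-3,3-dimethylcyclohexan-1-one | O=C1CCCC(C)(C)[C@@H]1CO | intermediate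
10 | [(1S)-2,2-dimethyl-6-methylidenecyclohexyl]methanol | C=C1CCCC(C)(C)[C@@H]1CO | intermediate
11 | (2S)-2-(iodomethyl)-1,1-dimethyl-3-methylidenecyclohexane | C=C1CCCC(C)(C)[C@@H]1CI | intermediate
12 | geranyl acetate, (2E)-3,7-dimethylocta-2,6-dien-1-yl acetate | CC(C)=CCC/C(C)=C/COC(C)=O | starting material
13 | (2E,6E)-8-hydroxy-3,7-dimethylocta-2,6-dien-1-yl acetate | OC/C(C)=C/CC/C(C)=C/COC(C)=O | intermediate
14 | (2E,6E)-8-bromo-3,7-dimethylocta-2,6-dien-1-yl acetate | BrC/C(C)=C/CC/C(C)=C/COC(C)=O | intermediate
15 | {[(1S)-2,2-dimethyl-6-methylidenecyclohexyl]methyl}magnesium iodide | C=C1CCCC(C)(C)[C@@H]1C[Mg]I | intermediate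
16 | (2E,6E)-9-[(1S)-2,2-dimethyl-6-methylidenecyclohexyl]-3,7-dimethylnona-2,6-dien-1-yl acetate | C=C1CCCC(C)(C)[C@@H]1CC/C(C)=C/CC/C(C)=C/COC(C)=O | intermediate
17 | (2E,6E)-9-[(1S)-2,2-dimethyl-6-methylidenecyclohexyl]-3,7-dimethylnona-2,6-dien-1-ol | C=C1CCCC(C)(C)[C@@H]1CC/C(C)=C/CC/C(C)=C/CO | intermediate
18 | Meldrum's acid, 2,2-dimethyl-1,3-dioxane-4,6-dione | CC1(C)OC(=O)CC(=O)O1 | starting material
19 | 3-{[(2E,6E)-9-[(1S)-2,2-dimethyl-6-methylidenecyclohexyl]-3,7-dimethylnona-2,6-dien-1-yl]oxy}-3-oxopropanoic acid | C=C1CCCC(C)(C)[C@@H]1CC/C(C)=C/CC/C(C)=C/COC(=O)CC(=O)O | target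

**Step count.** Total: 13 steps. Longest linear sequence: 11 steps (1–8, then 11–13).

**Steps most likely to fail**

Step 6. The activated oxirane may be opened at its terminal carbon by fluoride or undergo a hydride shift faster than the ring bond migrates, and part of the material may react by migration of the ring CH2. The fallback is the aluminium-promoted semipinacol rearrangement of an α-hydroxy mesylate, and it sets out from triol 6. Selective silylation of the primary hydroxyl (TBSCl, imidazole, CH2Cl2, 0 °C) should give (1R)-1-[(1S)-2-{[tert-butyl(dimethyl)silyl]oxy}-1-hydroxyethyl]-2,2-dimethylcyclopentan-1-ol F1. Mesylation of the secondary hydroxyl (MsCl, Et3N, CH2Cl2, −20 °C) should give (1S)-2-{[tert-butyl(dimethyl)silyl]oxy}-1-[(1R)-1-hydroxy-2,2-dimethylcyclopentyl]ethyl methanesulfonate F2. Et3Al (CH2Cl2, −78 → 0 °C) should convert F2 through its aluminium alkoxide, with the same CMe2 shift and inversion, into (2R)-2-({[tert-butyl(dimethyl)silyl]oxy}methyl)-3,3-dimethylcyclohexan-1-one F3. HF·pyridine (THF, 0 °C) removes the silyl group, and the route is rejoined at 9.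

Step 11. Magnesium insertion into the hindered iodide may give Wurtz-type homocoupling, and the copper-catalysed step may lose regiocontrol (attack at the γ-carbon of the allylic bromide) or touch the acetate. The fallback is a sulfone alkylation, and it sets out from iodide 11. PhSO2Na (DMF, 80 °C) should give {[(1S)-2,2-dimethyl-6-methylidenecyclohexyl]methanesulfonyl}benzene F4. Deprotonation (n-BuLi, THF, −78 °C) and alkylation with 14 should give (2E,6E)-9-(benzenesulfonyl)-9-[(1S)-2,2-dimethyl-6-methylidenecyclohexyl]-3,7-dimethylnona-2,6-dien-1-yl acetate F5 as a mixture of epimers at the sulfonyl carbon. Mg in MeOH (rt) should cleave the C–S bond reductively and methanolyse the acetate, and the route is rejoined at 17.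

Step 7. Addition to the hindered carbonyl group may be slow, and under the Lewis-acidic medium the β-hydroxy ketone may dehydrate or epimerise. The fallback is a Peterson olefination, and it sets out from 9. Me3SiCH2Li with CeCl3 (THF, −78 °C, excess) should add to the ketone and give (2R)-2-(hydroxymethyl)-3,3-dimethyl-1-[(trimethylsilyl)methyl]cyclohexan-1-ol F6 as a mixture of epimers at the carbinol carbon. KH (THF, rt) should then effect the syn-elimination to the exocyclic alkene, and the route is rejoined at 10.

**Further compounds**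

F1 | step 6 | (1R)-1-[(1S)-2-{[tert-butyl(dimethyl)silyl]oxy}-1-hydroxyethyl]-2,2-dimethylcyclopentan-1-ol | CC(C)(C)[Si](C)(C)OC[C@H](O)[C@@]1(O)CCCC1(C)C
F2 | step 6 | (1S)-2-{[tert-butyl(dimethyl)silyl]oxy}-1-[(1R)-1-hydroxy-2,2-dimethylcyclopentyl]ethyl methanesulfonate | CC(C)(C)[Si](C)(C)OC[C@H](OS(C)(=O)=O)[C@@]1(O)CCCC1(C)C
F3 | step 6 | (2R)-2-({[tert-butyl(dimethyl)silyl]oxy}methyl)-3,3-dimethylcyclohexan-1-one | O=C1CCCC(C)(C)[C@@H]1CO[Si](C)(C)C(C)(C)C
F4 | step 11 | {[(1S)-2,2-dimethyl-6-methylidenecyclohexyl]methanesulfonyl}benzene | C=C1CCCC(C)(C)[C@@H]1CS(=O)(=O)c1ccccc1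
F5 | step 11 | (2E,6E)-9-(benzenesulfonyl)-9-[(1S)-2,2-dimethyl-6-methylidenecyclohexyl]-3,7-dimethylnona-2,6-dien-1-yl acetate | C=C1CCCC(C)(C)[C@@H]1C(C/C(C)=C/CC/C(C)=C/COC(C)=O)S(=O)(=O)c1ccccc1
F6 | step 7 | (2R)-2-(hydroxymethyl)-3,3-dimethyl-1-[(trimethylsilyl)methyl]cyclohexan-1-ol | C[Si](C)(C)CC1(O)CCCC(C)(C)[C@@H]1CO
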